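The earlier runs and the new flask were computed with made-up constants; noise was put on by code.

I began with the grey run.

| setting | teal | grey | flask |
|---|---|---|---|
| solid substrate | 0.14 M | 0.070 M | 0.14 M |
| protic impurity | 0.042 M | 0.042 M | 0.0420 M |
| remark | the very flask that is asked about, followed so far | run made earlier |  |
| time |  |  | 40 min |

- teal (time / min: isomer of the product A / %, target / %): 0.500: 0, 0; 1.00: 0, 3; 2.00: 1, 8; 4.00: 5, 20; 8.00: 11, 35
- grey (time / min: isomer of the product A / %, target / %): 6.00: 6, 39; 12.0: 15, 32; 15.0: 12, 26; 25.0: 16, 13; 30.0: 17, 12

(standard deviation of a reading: 1.5 percentage points)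

- ratio of isomer of the product A to target at 80 s
- ratio of isomer of the product A to target at 8.0 min
- ratio of isomer of the product A to target at 40 min

- given per volume of solution although it is solid: solid substrate
- at the start none of the solid substrate is in solution

I took the target's own concentration to set the order of its late fall in the grey run, so the loss per minute goes with the target present. The grey readings of 32 % at 12.0 min and 12 % at 30.0 min give a first-order fall of 0.0545 min⁻¹. So, as a reading, 12.7 min is the target's apparent half-life, the time in which the target present halves in the grey run, net of any target still being made over those minutes.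

I built the teal flask up from its reading at 8.00 min. With the main step and no loss, the ratio of isomer of the product A to target stayed at 0.314. Then I added the fall:

target at 40 min = 35 % × exp(−0.0545 min⁻¹ × 32.0 min) = 6.12 %

If the lost target all became isomer of the product A, that isomer would reach 39.9 %, and the ratio 6.52. Last I added the isomer's own stall: in the grey run it gained 2 percentage points between 12.0 min and 30.0 min. Holding it at 17 % gave me:

ratio at 40 min = 17 % / 6.12 % = 2.78

The forecast gave 0.08, 0.31 and 0.8, arguing of the impurity “so it should run out sooner and more target should survive”. My last ratio stood higher than the forecast's.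

The teal flask gave 0.0310, 0.189 and 2.06.

    starting material + protic impurity → quenched substrate (k = 0.0900 M⁻¹ s⁻¹)
    starting material ⇌ target (K = 3.10, k = 0.00610 s⁻¹)
    solid substrate ⇌ starting material, rate k3*(cs3 - [starting material]) while solid is left; crystals form when [starting material] > cs3 (solubility = 0.0950 M, k = 0.00480 s⁻¹)
    isomer of the product A ⇌ isomer of the product B (K = 2.10, k = 0.00240 s⁻¹)
    target ⇌ isomer of the product A (K = 16.0, k = 0.00110 s⁻¹)

From 26.0 % of target at 20.0 min, the apparent half-life gives 8.74 % at 40.0 min, and the teal flask held 10.1 %, with 20.8 % of isomer of the product A. The neighbour flask, charged with 0.24 M of solid substrate, ended at 14.9 % of target and 23.7 % of that isomer, a ratio of 1.59. In concentration, the neighbour flask's target stood at 0.0358 M against 0.0141 M in the teal flask, a factor of 2.53, which the grey run's apparent half-life spans in 17.0 min.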